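**Convention.** Target locants used in the text: ring B = C1 (quaternary, CH2OH), C2 (CH with the 3-hydroxypropyl chain), C3 (enal-bearing carbon), C4, C5, C6 (tertiary carbinol); ring A = the (1R,3S)-2,2,3-trimethyl-6-methylidenecyclohexyl unit. The enal is Z (formyl syn to C2).

## Retrosynthetic overview

1. Last bond: Stille coupling of the ring B (E)-vinyl iodide 24 with the ring A (E)-vinylstannane 34 closes the (E,E)-diene.
2. 24 comes from ketone 21 (isopropenyl addition, oxidative allylic transposition to the Z-enal), and 21 from cyclohexanone 16 (MeMgBr, then hydrozirconation–iodination of the 2-alkyne).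
3. Key step: 16 from 1-alkenylcyclopentanol 14 by directed epoxidation and semipinacol ring expansion (five- to six-membered ring B; quaternary C1, CH2O and the C6 ketone formed together); 14 from cyclopentanone 9 and alkenyl Grignard 13.
4. 9 from 2-iodocyclopent-2-enone (CBS reduction, B-alkyl Suzuki, anti hydroboration); 34 from 2-methylcyclohex-2-enone (asymmetric conjugate methylation/methylation, bromoformylation, Stille, reductive allylic transposition).
5. Ring order: the ring A carbocycle is bought; ring B is made from a bought five-membered ring by the expansion; no other ring is formed.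

## Route

Step 1
Reactants: 1 2-iodocyclopent-2-en-1-one
Product: 2 (R)-2-iodocyclopent-2-en-1-ol
Conditions: (S)-2-methyl-CBS-oxazaborolidine (10 mol %), BH3·SMe2, THF, −20 °C
Reagents that add atoms: none
Why: Corey–Bakshi–Shibata reduction, in which the iodoalkenyl arm acts as the large group so hydride is delivered to one carbonyl face and sets the (R)-carbinol, a relay centre that later becomes the C3 ketone.

Step 2
Reactants: 2 (R)-2-iodocyclopent-2-en-1-ol
Product: 3 (R)-triethyl[(2-iodocyclopent-2-en-1-yl)oxy]silane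
Conditions: Et3SiCl, imidazole, CH2Cl2, 0 °C
Reagents that add atoms: chlorotriethylsilane, CC[Si](CC)(CC)Cl
Why: Standard silylation of a secondary allylic alcohol, giving an ether that can later be removed in the presence of primary TBS ethers.

Step 3
Reactants: 3 (R)-triethyl[(2-iodocyclopent-2-en-1-yl)oxy]silane; 4 tert-butyldimethyl(prop-2-en-1-yloxy)silane
Product: 6 (R)-tert-butyldimethyl(3-{5-[(triethylsilyl)oxy]cyclopent-1-en-1-yl}propoxy)silane, via B-alkyl-9-BBN 5 (not isolated)
Conditions: 4, 9-BBN, THF, 0 °C → rt; then 3, PdCl2(dppf) (5 mol %), AsPh3, Cs2CO3, DMF/H2O, rt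
Reagents that add atoms: none
Why: B-alkyl Suzuki–Miyaura coupling: anti-Markovnikov hydroboration of the allyl ether gives a primary alkylborane that couples with the vinyl iodide without touching the allylic stereocentre.

Step 4
Reactants: 6 (R)-tert-butyldimethyl(3-{5-[(triethylsilyl)oxy]cyclopent-1-en-1-yl}propoxy)silane
Product: 9 (2R,3R)-2-{3-[(tert-butyldimethylsilyl)oxy]propyl}-3-[(triethylsilyl)oxy]cyclopentan-1-one, via alkylborane 7 (not isolated), via borate ester 8 (not isolated)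
Conditions: BH3·THF, THF, 0 °C → rt; then N-methylmorpholine N-oxide (6 equiv), (n-Pr4N)RuO4 (5 mol %), 4 Å MS, CH2Cl2, rt
Reagents that add atoms: N-methylmorpholine N-oxide, C[N+]1([O-])CCOCC1
Why: Hydroboration occurs anti to the allylic silyloxy group with boron on the less substituted carbon, so the syn-delivered hydrogen sets C2 (side chain cis to OTES), and the C–B bond is then oxidised in the same flask by the amine N-oxide and Ley–Griffith oxidation to the ketone under neutral conditions that do not epimerise C2.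

Step 5
Reactants: 10 3-bromobut-3-en-1-ol
Product: 12 2-bromohept-1-en-5-yne, via triflate 11 (not isolated)
Conditions: Tf2O, 2,6-lutidine, CH2Cl2, −78 °C; then CH3C≡CLi, THF/DMPU, −78 → −20 °C
Reagents that add atoms: 1-propynyllithium, CC#C[Li]
Why: Triflation followed by SN2 alkynylation of the primary triflate with a lithium acetylide, which is fast at low temperature and leaves the vinyl bromide untouched.

Step 6
Reactants: 9 (2R,3R)-2-{3-[(tert-butyldimethylsilyl)oxy]propyl}-3-[(triethylsilyl)oxy]cyclopentan-1-one; 12 2-bromohept-1-en-5-yne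
Product: 14 (1S,2R,3R)-2-{3-[(tert-butyldimethylsilyl)oxy]propyl}-1-(hept-1-en-5-yn-2-yl)-3-[(triethylsilyl)oxy]cyclopentan-1-ol, via alkenyl Grignard 13 (not isolated)
Conditions: 12, Mg, THF, 40 °C; then 9, LaCl3·2LiCl (1 equiv), THF, −20 → 0 °C
Reagents that add atoms: none
Why: Lanthanum-assisted Grignard 1,2-addition (no enolisation or β-elimination) from the face opposite the two cis substituents, which places the new hydroxyl cis to the side chain and to OTES.

Step 7
Reactants: 14 (1S,2R,3R)-2-{3-[(tert-butyldimethylsilyl)oxy]propyl}-1-(hept-1-en-5-yn-2-yl)-3-[(triethylsilyl)oxy]cyclopentan-1-ol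
Product: 16 (2S,3S,4R)-2-{[(tert-butyldimethylsilyl)oxy]methyl}-3-{3-[(tert-butyldimethylsilyl)oxy]propyl}-2-(pent-3-yn-1-yl)-4-[(triethylsilyl)oxy]cyclohexan-1-one, via epoxy alcohol 15 (not isolated)
Conditions: VO(acac)2 (5 mol %), t-BuOOH (1.2 equiv), CH2Cl2, 0 °C → rt; then 2,6-di-tert-butylpyridine (1.5 equiv), TBSOTf (1.3 equiv), −78 → −40 °C
Reagents that add atoms: tert-butyl hydroperoxide, CC(C)(C)OO; tert-butyldimethylsilyl trifluoromethanesulfonate, CC(C)(C)[Si](C)(C)OS(=O)(=O)C(F)(F)F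
Why: Proposed new method: a one-flask hydroxyl-directed epoxidation/silyl triflate-triggered semipinacol ring expansion in which the vanadate ester epoxidises through the conformer where the ring CH2 rather than the substituted ring CH eclipses the pentynyl substituent (giving the (R)-oxirane 15), and O-silylation of the oxirane then makes the more substituted ring carbon, which lies anti to the breaking C–O bond, shift with inversion at the oxirane carbon and retention at the migrating carbon, so the six-membered ring, the C6 ketone and the quaternary C1 (CH2OTBS cis to the C2 side chain) form together; the closest known reaction types are vanadium-catalysed epoxidation of tertiary allylic alcohols and the Lewis acid or silyl triflate semipinacol rearrangement of 2,3-epoxy alcohols, which to my knowledge have not been run as a relay on an unstrained, stereochemically loaded cyclopentanol with in-flask silyl capture.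

Step 8
Reactants: 16 (2S,3S,4R)-2-{[(tert-butyldimethylsilyl)oxy]methyl}-3-{3-[(tert-butyldimethylsilyl)oxy]propyl}-2-(pent-3-yn-1-yl)-4-[(triethylsilyl)oxy]cyclohexan-1-one
Product: 17 (1S,2S,3S,4R)-2-{[(tert-butyldimethylsilyl)oxy]methyl}-3-{3-[(tert-butyldimethylsilyl)oxy]propyl}-1-methyl-2-(pent-3-yn-1-yl)-4-[(triethylsilyl)oxy]cyclohexan-1-ol
Conditions: MeMgBr, LaCl3·2LiCl, THF, −20 → 0 °C
Reagents that add atoms: methylmagnesium bromide, C[Mg]Br
Why: Grignard addition from the ring face that carries only the pentynyl chain, since CH2OTBS, the C2 side chain and OTES all shield the other face, which gives the C6 carbinol with OH cis to CH2OTBS and methyl cis to the chain.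

Step 9
Reactants: 17 (1S,2S,3S,4R)-2-{[(tert-butyldimethylsilyl)oxy]methyl}-3-{3-[(tert-butyldimethylsilyl)oxy]propyl}-1-methyl-2-(pent-3-yn-1-yl)-4-[(triethylsilyl)oxy]cyclohexan-1-ol
Product: 19 (1S,2S,3S,4R)-2-{[(tert-butyldimethylsilyl)oxy]methyl}-3-{3-[(tert-butyldimethylsilyl)oxy]propyl}-2-[(3E)-4-iodopent-3-en-1-yl]-1-methyl-4-[(triethylsilyl)oxy]cyclohexan-1-ol, via alkenylzirconocene 18 (not isolated)
Conditions: Cp2Zr(H)Cl (3 equiv), THF, 40 °C; then I2, THF, 0 °C
Reagents that add atoms: iodine, II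
Why: Hydrozirconation is a syn addition and excess Cp2Zr(H)Cl equilibrates the alkenylzirconium to the less hindered regioisomer (Zr next to the methyl), so iodinolysis with retention gives the (E)-2-iodoalkene.

Step 10
Reactants: 19 (1S,2S,3S,4R)-2-{[(tert-butyldimethylsilyl)oxy]methyl}-3-{3-[(tert-butyldimethylsilyl)oxy]propyl}-2-[(3E)-4-iodopent-3-en-1-yl]-1-methyl-4-[(triethylsilyl)oxy]cyclohexan-1-ol
Product: 21 (2S,3S,4S)-3-{[(tert-butyldimethylsilyl)oxy]methyl}-2-{3-[(tert-butyldimethylsilyl)oxy]propyl}-4-hydroxy-3-[(3E)-4-iodopent-3-en-1-yl]-4-methylcyclohexan-1-one, via secondary alcohol 20 (not isolated)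
Conditions: IBX (3 equiv), DMSO, rt
Reagents that add atoms: none
Why: IBX in DMSO cleaves the triethylsilyl ether while TBS ethers and the tertiary alcohol stay untouched, then oxidises the freed secondary alcohol to the C3 ketone (IBX oxidation) under non-epimerising conditions.

Step 11
Reactants: 21 (2S,3S,4S)-3-{[(tert-butyldimethylsilyl)oxy]methyl}-2-{3-[(tert-butyldimethylsilyl)oxy]propyl}-4-hydroxy-3-[(3E)-4-iodopent-3-en-1-yl]-4-methylcyclohexan-1-one
Product: 22 (2S,3S,4S)-3-{[(tert-butyldimethylsilyl)oxy]methyl}-2-{3-[(tert-butyldimethylsilyl)oxy]propyl}-3-[(3E)-4-iodopent-3-en-1-yl]-4-methyl-1-(prop-1-en-2-yl)cyclohexane-1,4-diol (both C1 epimers)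
Conditions: CH2=C(CH3)MgBr (4 equiv), LaCl3·2LiCl, THF, 0 °C
Reagents that add atoms: isopropenylmagnesium bromide, C=C(C)[Mg]Br
Why: Lanthanum-assisted Grignard addition to the hindered, enolisable ketone; the new carbinol centre is of no consequence because it becomes sp2 in the next step.

Step 12
Reactants: 22 (2S,3S,4S)-3-{[(tert-butyldimethylsilyl)oxy]methyl}-2-{3-[(tert-butyldimethylsilyl)oxy]propyl}-3-[(3E)-4-iodopent-3-en-1-yl]-4-methyl-1-(prop-1-en-2-yl)cyclohexane-1,4-diol
Product: 23 (2Z)-2-{(2R,3S,4S)-3-{[(tert-butyldimethylsilyl)oxy]methyl}-2-{3-[(tert-butyldimethylsilyl)oxy]propyl}-4-hydroxy-3-[(3E)-4-iodopent-3-en-1-yl]-4-methylcyclohexylidene}propanal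
Conditions: (C5H5NH)[CrO3Cl] (3 equiv), NaOAc, 4 Å MS, CH2Cl2, rt
Reagents that add atoms: pyridinium chlorochromate, [O-][Cr](=O)(=O)Cl.c1cc[nH+]cc1
Why: Babler–Dauben oxidative transposition (chromate ester 1,3-shift, then oxidation of the primary allylic chromate), in which the methyl group turns toward the less hindered ring CH2 so the formyl group ends syn to C2, which is also the isomer favoured at equilibrium; the tertiary C6 alcohol is not allylic and stays.

Step 13
Reactants: 23 (2Z)-2-{(2R,3S,4S)-3-{[(tert-butyldimethylsilyl)oxy]methyl}-2-{3-[(tert-butyldimethylsilyl)oxy]propyl}-4-hydroxy-3-[(3E)-4-iodopent-3-en-1-yl]-4-methylcyclohexylidene}propanal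
Product: 24 (2Z)-2-{(2R,3S,4S)-4-hydroxy-3-(hydroxymethyl)-2-(3-hydroxypropyl)-3-[(3E)-4-iodopent-3-en-1-yl]-4-methylcyclohexylidene}propanal
Conditions: HF·pyridine, pyridine, THF, 0 °C → rt
Reagents that add atoms: none
Why: Buffered fluoride desilylation removes both primary TBS ethers without affecting the enal, the vinyl iodide or the tertiary alcohol.

Step 14
Reactants: 25 2-methylcyclohex-2-en-1-one
Product: 28 (S)-2,2,3-trimethylcyclohexan-1-one, via aluminium enolate 26 (not isolated), via lithium enolate 27 (not isolated)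
Conditions: Me3Al, Cu(OTf)2 (2 mol %), chiral phosphoramidite ligand (4 mol %, enantiomer giving S), Et2O, −30 °C; then MeLi, THF/DMPU, MeI, −30 → 0 °C
Reagents that add atoms: trimethylaluminium, C[Al](C)C; iodomethane, CI
Why: Copper-catalysed asymmetric conjugate addition sets the secondary methyl stereocentre under ligand control, and the regiodefined enolate is then C-methylated to build the gem-dimethyl carbon (tandem conjugate addition–enolate alkylation).

Step 15
Reactants: 28 (S)-2,2,3-trimethylcyclohexan-1-one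
Product: 29 (S)-2-bromo-3,3,4-trimethylcyclohex-1-ene-1-carbaldehyde
Conditions: PBr3, DMF, CHCl3, 0 → 60 °C; NaOAc (aq)
Reagents that add atoms: N,N-dimethylformamide, CN(C)C=O; phosphorus tribromide, BrP(Br)Br; water, O
Why: Vilsmeier–Haack bromoformylation, regiospecific because the ketone has only one enolisable side, places the formyl group on the future methylidene carbon and bromine on the future ring stereocentre.

Step 16
Reactants: 29 (S)-2-bromo-3,3,4-trimethylcyclohex-1-ene-1-carbaldehyde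
Product: 30 (S)-3,3,4-trimethyl-2-[(E)-2-(tributylstannyl)ethenyl]cyclohex-1-ene-1-carbaldehyde
Conditions: (E)-Bu3SnCH=CHSnBu3 (3 equiv), Pd(PPh3)4 (5 mol %), toluene, 80 °C
Reagents that add atoms: (E)-1,2-bis(tributylstannyl)ethene, CCCC[Sn](CCCC)(CCCC)/C=C/[Sn](CCCC)(CCCC)CCCC
Why: Stille coupling of the activated β-bromo enal with excess distannane gives mono-coupling with retention of the E geometry and leaves a vinylstannane for the final union.

Step 17
Reactants: 30 (S)-3,3,4-trimethyl-2-[(E)-2-(tributylstannyl)ethenyl]cyclohex-1-ene-1-carbaldehyde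
Product: 31 {(S)-3,3,4-trimethyl-2-[(E)-2-(tributylstannyl)ethenyl]cyclohex-1-en-1-yl}methanol
Conditions: NaBH4, CeCl3·7H2O, MeOH, −20 °C
Reagents that add atoms: none
Why: Luche reduction gives clean 1,2-reduction of the dienal to the primary allylic alcohol.

Step 18
Reactants: 31 {(S)-3,3,4-trimethyl-2-[(E)-2-(tributylstannyl)ethenyl]cyclohex-1-en-1-yl}methanol
Product: 34 tributyl{(E)-2-[(1R,3S)-2,2,3-trimethyl-6-methylidenecyclohexyl]ethenyl}stannane, via sulfonylhydrazine 32 (not isolated), via allylic diazene 33 (not isolated)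
Conditions: 2-nitrobenzenesulfonylhydrazide, PPh3, diethyl azodicarboxylate, N-methylmorpholine, −30 °C → rt
Reagents that add atoms: none
Why: Myers reductive 1,3-transposition (Mitsunobu N-alkylation, loss of sulfinic acid, retro-ene loss of N2 from the allylic diazene) moves the alkene to the exocyclic position and delivers hydrogen to the ring carbon axially, anti to the pseudoaxial methyl of the gem-dimethyl group in the half-chair with the secondary methyl equatorial, which leaves the stannylvinyl group equatorial and cis to that methyl.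

Step 19
Reactants: 24 (2Z)-2-{(2R,3S,4S)-4-hydroxy-3-(hydroxymethyl)-2-(3-hydroxypropyl)-3-[(3E)-4-iodopent-3-en-1-yl]-4-methylcyclohexylidene}propanal; 34 tributyl{(E)-2-[(1R,3S)-2,2,3-trimethyl-6-methylidenecyclohexyl]ethenyl}stannane
Product: 35 (2Z)-2-{(2R,3S,4S)-4-hydroxy-3-(hydroxymethyl)-2-(3-hydroxypropyl)-4-methyl-3-[(3E,5E)-4-methyl-6-[(1R,3S)-2,2,3-trimethyl-6-methylidenecyclohexyl]hexa-3,5-dien-1-yl]cyclohexylidene}propanal
Conditions: Pd2(dba)3 (5 mol %), AsPh3 (20 mol %), N-methylpyrrolidone, rt → 40 °C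
Reagents that add atoms: none
Why: Stille coupling proceeds with retention at both alkenyl partners, tolerates the free hydroxyls and the enal, and forms the (E,E)-diene as the last bond so the acid-sensitive ring A is never exposed to the ring B oxidations.

## Compound list

1 | 2-iodocyclopent-2-en-1-one | O=C1CCC=C1I | starting material
2 | (R)-2-iodocyclopent-2-en-1-ol | O[C@@H]1CCC=C1I | intermediate
3 | (R)-triethyl[(2-iodocyclopent-2-en-1-yl)oxy]silane | CC[Si](CC)(CC)O[C@@H]1CCC=C1I | intermediate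
4 | tert-butyldimethyl(prop-2-en-1-yloxy)silane (allyl alcohol TBS ether) | C=CCO[Si](C)(C)C(C)(C)C | starting material
5 | 9-{3-[(tert-butyldimethylsilyl)oxy]propyl}-9-borabicyclo[3.3.1]nonane | CC(C)(C)[Si](C)(C)OCCCB1C2CCCC1CCC2 | intermediate
6 | (R)-tert-butyldimethyl(3-{5-[(triethylsilyl)oxy]cyclopent-1-en-1-yl}propoxy)silane | CC[Si](CC)(CC)O[C@@H]1CCC=C1CCCO[Si](C)(C)C(C)(C)C | intermediate
7 | {(1R,2S,3R)-2-{3-[(tert-butyldimethylsilyl)oxy]propyl}-3-[(triethylsilyl)oxy]cyclopentyl}borane (drawn at the monoalkylborane stage; boron trans to the side chain) | B[C@@H]1CC[C@@H](O[Si](CC)(CC)CC)[C@H]1CCCO[Si](C)(C)C(C)(C)C | intermediate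
8 | (1R,2S,3R)-2-{3-[(tert-butyldimethylsilyl)oxy]propyl}-3-[(triethylsilyl)oxy]cyclopentyl dihydrogen borate | OB(O)O[C@@H]1CC[C@@H](O[Si](CC)(CC)CC)[C@H]1CCCO[Si](C)(C)C(C)(C)C | intermediate
9 | (2R,3R)-2-{3-[(tert-butyldimethylsilyl)oxy]propyl}-3-[(triethylsilyl)oxy]cyclopentan-1-one (2,3-cis) | O=C1CC[C@@H](O[Si](CC)(CC)CC)[C@H]1CCCO[Si](C)(C)C(C)(C)C | intermediate
10 | 3-bromobut-3-en-1-ol | OCCC(Br)=C | starting material
11 | 3-bromobut-3-en-1-yl trifluoromethanesulfonate | C=C(Br)CCOS(=O)(=O)C(F)(F)F | intermediate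
12 | 2-bromohept-1-en-5-yne | C=C(Br)CCC#CC | intermediate
13 | (hept-1-en-5-yn-2-yl)magnesium bromide | C=C([Mg]Br)CCC#CC | intermediate
14 | (1S,2R,3R)-2-{3-[(tert-butyldimethylsilyl)oxy]propyl}-1-(hept-1-en-5-yn-2-yl)-3-[(triethylsilyl)oxy]cyclopentan-1-ol (OH, side chain and OTES all cis) | C=C(CCC#CC)[C@]1(O)CC[C@@H](O[Si](CC)(CC)CC)[C@H]1CCCO[Si](C)(C)C(C)(C)C | intermediate
15 | (1S,2R,3R)-2-{3-[(tert-butyldimethylsilyl)oxy]propyl}-1-[(2R)-2-(pent-3-yn-1-yl)oxiran-2-yl]-3-[(triethylsilyl)oxy]cyclopentan-1-ol | CC#CCC[C@@]1(CO1)[C@]2(O)CC[C@@H](O[Si](CC)(CC)CC)[C@H]2CCCO[Si](C)(C)C(C)(C)C | intermediate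
16 | (2S,3S,4R)-2-{[(tert-butyldimethylsilyl)oxy]methyl}-3-{3-[(tert-butyldimethylsilyl)oxy]propyl}-2-(pent-3-yn-1-yl)-4-[(triethylsilyl)oxy]cyclohexan-1-one | CC#CCC[C@@]1(CO[Si](C)(C)C(C)(C)C)[C@H](CCCO[Si](C)(C)C(C)(C)C)[C@H](O[Si](CC)(CC)CC)CCC1=O | intermediate
17 | (1S,2S,3S,4R)-2-{[(tert-butyldimethylsilyl)oxy]methyl}-3-{3-[(tert-butyldimethylsilyl)oxy]propyl}-1-methyl-2-(pent-3-yn-1-yl)-4-[(triethylsilyl)oxy]cyclohexan-1-ol | CC#CCC[C@@]1(CO[Si](C)(C)C(C)(C)C)[C@H](CCCO[Si](C)(C)C(C)(C)C)[C@H](O[Si](CC)(CC)CC)CC[C@]1(C)O | intermediate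
18 | alkenylzirconocene chloride of 17: Cp2Zr(Cl) on the methyl-bearing alkene carbon, Zr trans to the ring-side CH2 (E), ring stereocentres as in 17, drawn with the free hydroxyl | Cl[Zr](C2C=CC=C2)(C2C=CC=C2)/C(C)=C/CC[C@@]1(CO[Si](C)(C)C(C)(C)C)[C@H](CCCO[Si](C)(C)C(C)(C)C)[C@H](O[Si](CC)(CC)CC)CC[C@]1(C)O | intermediate
19 | (1S,2S,3S,4R)-2-{[(tert-butyldimethylsilyl)oxy]methyl}-3-{3-[(tert-butyldimethylsilyl)oxy]propyl}-2-[(3E)-4-iodopent-3-en-1-yl]-1-methyl-4-[(triethylsilyl)oxy]cyclohexan-1-ol | I/C(C)=C/CC[C@@]1(CO[Si](C)(C)C(C)(C)C)[C@H](CCCO[Si](C)(C)C(C)(C)C)[C@H](O[Si](CC)(CC)CC)CC[C@]1(C)O | intermediate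
20 | (1S,2S,3S,4R)-2-{[(tert-butyldimethylsilyl)oxy]methyl}-3-{3-[(tert-butyldimethylsilyl)oxy]propyl}-2-[(3E)-4-iodopent-3-en-1-yl]-1-methylcyclohexane-1,4-diol | I/C(C)=C/CC[C@@]1(CO[Si](C)(C)C(C)(C)C)[C@H](CCCO[Si](C)(C)C(C)(C)C)[C@H](O)CC[C@]1(C)O | intermediate
21 | (2S,3S,4S)-3-{[(tert-butyldimethylsilyl)oxy]methyl}-2-{3-[(tert-butyldimethylsilyl)oxy]propyl}-4-hydroxy-3-[(3E)-4-iodopent-3-en-1-yl]-4-methylcyclohexan-1-one | I/C(C)=C/CC[C@@]1(CO[Si](C)(C)C(C)(C)C)[C@H](CCCO[Si](C)(C)C(C)(C)C)C(=O)CC[C@]1(C)O | intermediate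
22 | (2S,3S,4S)-3-{[(tert-butyldimethylsilyl)oxy]methyl}-2-{3-[(tert-butyldimethylsilyl)oxy]propyl}-3-[(3E)-4-iodopent-3-en-1-yl]-4-methyl-1-(prop-1-en-2-yl)cyclohexane-1,4-diol (mixture of C1 epimers, centre left undefined) | I/C(C)=C/CC[C@@]1(CO[Si](C)(C)C(C)(C)C)[C@H](CCCO[Si](C)(C)C(C)(C)C)C(O)(C(C)=C)CC[C@]1(C)O | intermediate
23 | (2Z)-2-{(2R,3S,4S)-3-{[(tert-butyldimethylsilyl)oxy]methyl}-2-{3-[(tert-butyldimethylsilyl)oxy]propyl}-4-hydroxy-3-[(3E)-4-iodopent-3-en-1-yl]-4-methylcyclohexylidene}propanal | I/C(C)=C/CC[C@@]1(CO[Si](C)(C)C(C)(C)C)[C@H](CCCO[Si](C)(C)C(C)(C)C)/C(=C(/C)C=O)CC[C@]1(C)O | intermediate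
24 | (2Z)-2-{(2R,3S,4S)-4-hydroxy-3-(hydroxymethyl)-2-(3-hydroxypropyl)-3-[(3E)-4-iodopent-3-en-1-yl]-4-methylcyclohexylidene}propanal | I/C(C)=C/CC[C@@]1(CO)[C@H](CCCO)/C(=C(/C)C=O)CC[C@]1(C)O | intermediate
25 | 2-methylcyclohex-2-en-1-one | CC1=CCCCC1=O | starting material
26 | dimethylaluminium (S)-2,3-dimethylcyclohex-1-en-1-olate | C[Al](C)OC1=C(C)[C@@H](C)CCC1 | intermediate
27 | lithium (S)-2,3-dimethylcyclohex-1-en-1-olate | [Li]OC1=C(C)[C@@H](C)CCC1 | intermediate
28 | (S)-2,2,3-trimethylcyclohexan-1-one | O=C1CCC[C@H](C)C1(C)C | intermediate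
29 | (S)-2-bromo-3,3,4-trimethylcyclohex-1-ene-1-carbaldehyde | O=CC1=C(Br)C(C)(C)[C@@H](C)CC1 | intermediate
30 | (S)-3,3,4-trimethyl-2-[(E)-2-(tributylstannyl)ethenyl]cyclohex-1-ene-1-carbaldehyde | O=CC1=C(/C=C/[Sn](CCCC)(CCCC)CCCC)C(C)(C)[C@@H](C)CC1 | intermediate
31 | {(S)-3,3,4-trimethyl-2-[(E)-2-(tributylstannyl)ethenyl]cyclohex-1-en-1-yl}methanol | OCC1=C(/C=C/[Sn](CCCC)(CCCC)CCCC)C(C)(C)[C@@H](C)CC1 | intermediate
32 | N-({(S)-3,3,4-trimethyl-2-[(E)-2-(tributylstannyl)ethenyl]cyclohex-1-en-1-yl}methyl)-2-nitrobenzenesulfonohydrazide (alkylated on the sulfonylated nitrogen) | NN(CC1=C(/C=C/[Sn](CCCC)(CCCC)CCCC)C(C)(C)[C@@H](C)CC1)S(=O)(=O)c1ccccc1[N+](=O)[O-] | intermediate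
33 | ({(S)-3,3,4-trimethyl-2-[(E)-2-(tributylstannyl)ethenyl]cyclohex-1-en-1-yl}methyl)diazene | N=NCC1=C(/C=C/[Sn](CCCC)(CCCC)CCCC)C(C)(C)[C@@H](C)CC1 | intermediate
34 | tributyl{(E)-2-[(1R,3S)-2,2,3-trimethyl-6-methylidenecyclohexyl]ethenyl}stannane (ring substituents cis) | C=C1CC[C@H](C)C(C)(C)[C@@H]1/C=C/[Sn](CCCC)(CCCC)CCCC | intermediate
35 | (2Z)-2-{(2R,3S,4S)-4-hydroxy-3-(hydroxymethyl)-2-(3-hydroxypropyl)-4-methyl-3-[(3E,5E)-4-methyl-6-[(1R,3S)-2,2,3-trimethyl-6-methylidenecyclohexyl]hexa-3,5-dien-1-yl]cyclohexylidene}propanal | C=C1CC[C@H](C)C(C)(C)[C@@H]1/C=C/C(C)=C/CC[C@@]1(CO)[C@H](CCCO)/C(=C(/C)C=O)CC[C@]1(C)O | target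

## Step count and risks

Total step count: 19. Longest linear sequence: 13 (steps 1–4, 6–13 and 19).

Three steps most likely to fail:

**Step 7 (the proposed new ring expansion).** Possible failures are shift of the unsubstituted ring CH2 instead of C2, attack of the neighbouring silyloxy oxygen on the activated oxirane, or enol silylation of the product. The fallback uses known chemistry in separate operations. It sets out from 14 and comes back at 16. The epoxy alcohol 15 is made and isolated (VO(acac)2, t-BuOOH; or Hf(Ot-Bu)4 with a chiral bishydroxamic acid ligand and cumene hydroperoxide if reagent control of the oxirane centre is needed). 15 is then rearranged with ZnBr2 (or BF3·OEt2) in CH2Cl2 at −20 °C, the classical Lewis acid semipinacol rearrangement of a 2,3-epoxy alcohol, to (2S,3S,4R)-3-{3-[(tert-butyldimethylsilyl)oxy]propyl}-2-(hydroxymethyl)-2-(pent-3-yn-1-yl)-4-[(triethylsilyl)oxy]cyclohexan-1-one F1. F1 is silylated with TBSCl and imidazole to give 16.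

**Step 18 (reductive transposition that sets the ring A stereocentre).** The diazene may deliver hydrogen with poor facial selectivity, or the sulfinic acid may protodestannylate the vinylstannane. The fallback sets out from 31 and comes back at 34 and changes the hydride source and mechanism. 31 is converted with CBr4 and PPh3 into tributyl{(E)-2-[(5S)-2-(bromomethyl)-5,6,6-trimethylcyclohex-1-en-1-yl]ethenyl}stannane F2. F2 is reduced by a copper hydride SN2′ substitution ((IPr)CuCl catalyst, NaOt-Bu, polymethylhydrosiloxane, THF), which puts hydride on the ring carbon from the less hindered face and moves the alkene to the exocyclic position.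

**Step 12 (oxidative transposition to the tetrasubstituted enal).** The tertiary allylic alcohol may ionise, or an E/Z mixture may form. The fallback sets out from 21 and comes back at 23 and replaces addition/transposition by olefination. Horner–Wadsworth–Emmons reaction of 21 with diethyl (1-cyanoethyl)phosphonate and NaH in THF gives (2Z)-2-{(2R,3S,4S)-3-{[(tert-butyldimethylsilyl)oxy]methyl}-2-{3-[(tert-butyldimethylsilyl)oxy]propyl}-4-hydroxy-3-[(3E)-4-iodopent-3-en-1-yl]-4-methylcyclohexylidene}propanenitrile F3 (with its E isomer). Reduction with i-Bu2AlH in toluene at −78 °C and mild acid hydrolysis of the imine gives 23, and any E isomer is equilibrated with a trace of iodine.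

## Further compounds

F1 | step 7 | (2S,3S,4R)-3-{3-[(tert-butyldimethylsilyl)oxy]propyl}-2-(hydroxymethyl)-2-(pent-3-yn-1-yl)-4-[(triethylsilyl)oxy]cyclohexan-1-one | CC#CCC[C@@]1(CO)[C@H](CCCO[Si](C)(C)C(C)(C)C)[C@H](O[Si](CC)(CC)CC)CCC1=O
F2 | step 18 | tributyl{(E)-2-[(5S)-2-(bromomethyl)-5,6,6-trimethylcyclohex-1-en-1-yl]ethenyl}stannane | BrCC1=C(/C=C/[Sn](CCCC)(CCCC)CCCC)C(C)(C)[C@@H](C)CC1
F3 | step 12 | (2Z)-2-{(2R,3S,4S)-3-{[(tert-butyldimethylsilyl)oxy]methyl}-2-{3-[(tert-butyldimethylsilyl)oxy]propyl}-4-hydroxy-3-[(3E)-4-iodopent-3-en-1-yl]-4-methylcyclohexylidene}propanenitrile | I/C(C)=C/CC[C@@]1(CO[Si](C)(C)C(C)(C)C)[C@H](CCCO[Si](C)(C)C(C)(C)C)/C(=C(/C)C#N)CC[C@]1(C)O
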